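**Retrosynthetic overview**

1. Target 38 ← MnO2 oxidation and desilylation ← B-alkyl Suzuki–Miyaura union of the ring vinyl group of 21 with vinyl iodide 34 (from 3-methylbut-2-enal by asymmetric propargylation, two carboalumination–iodination/Negishi cycles and a hydroxyl-directed epoxidation).
2. 21 ← fused δ-lactone 16, whose ring fixes the Z enal geometry and is reduced away to the hydroxypropyl chain and the allylic alcohol; 16 ← bridged keto lactone 13 by isopropenyl addition and rhenium-catalysed transposition with acyl shift.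
3. Key disconnection: the ring bond between the CH carbon that carries the hydroxypropyl chain and the neighbouring quaternary carbon (methyl + side chain). Enabling feature: the quaternary carbon sits next to the tertiary carbinol carbon (C–O vicinal to the new C–C bond, a vinyl epoxide/π-allyl retron); the CH carbon lies between the ring carbon that becomes the alkylidene carbon and the first chain carbon, which can both be carbonyls (β-keto ester); carbinol oxygen and that chain are 1,3-cis on the ring, so a bridged γ-lactone locks the CH centre.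
4. Cyclisation precursor 11 ← Sharpless epoxidation of Z allylic alcohol 8 ← acetoacetate dianion + bromide 4 ← 2,3-dimethylmaleic anhydride (ring-enforced Z tetrasubstituted alkene).
5. Ring order: the cyclohexane is the only carbocycle and forms in the key step. The bridged γ-lactone (same step) and the fused δ-lactone (step 11) are temporary; they are opened in steps 11 and 12–13.

Key step: step 9

Assumption: in step 17 the (S)-enantiomer of the chiral phosphoric acid TRIP is taken to deliver the (S)-carbinol, by analogy with aryl and alkenyl aldehydes; the mirror-image catalyst would be used if the sense were opposite.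

**Route**

Step 1
Reactants: 1 2,3-dimethylmaleic anhydride (3,4-dimethylfuran-2,5-dione)
Product: 2 (2Z)-2,3-dimethylbut-2-ene-1,4-diol
Conditions: LiAlH4, THF, 0 °C to reflux
Reagents that add atoms: none
Why: Hydride reduction of the cyclic anhydride with LiAlH4 should give the diol, and the five-membered ring of 1 guarantees the Z geometry of the tetrasubstituted alkene on which all later ring stereochemistry rests.

Step 2
Reactants: 2 (2Z)-2,3-dimethylbut-2-ene-1,4-diol
Product: 3 (2Z)-4-{[tert-butyl(dimethyl)silyl]oxy}-2,3-dimethylbut-2-en-1-ol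
Conditions: NaH (1.0 equiv), THF, 0 °C; then TBSCl (1.0 equiv), 0 to 23 °C
Reagents that add atoms: tert-butyl(chloro)dimethylsilane, CC(C)(C)[Si](C)(C)Cl
Why: Monosilylation of the symmetrical diol through its sparingly soluble monosodium alkoxide (Williamson-type O-silylation) should differentiate the two allylic termini without creating a stereocentre.

Step 3
Reactants: 3 (2Z)-4-{[tert-butyl(dimethyl)silyl]oxy}-2,3-dimethylbut-2-en-1-ol
Product: 4 {[(2Z)-4-bromo-2,3-dimethylbut-2-en-1-yl]oxy}(tert-butyl)dimethylsilane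
Conditions: CBr4, PPh3, CH2Cl2, 0 °C
Reagents that add atoms: tetrabromomethane, BrC(Br)(Br)Br
Why: The Appel reaction should convert the primary allylic alcohol into the bromide under neutral conditions that leave the silyl ether and the alkene geometry untouched.

Step 4
Reactants: 5 methyl 3-oxobutanoate (methyl acetoacetate); 4 {[(2Z)-4-bromo-2,3-dimethylbut-2-en-1-yl]oxy}(tert-butyl)dimethylsilane
Product: 7 methyl (6Z)-8-{[tert-butyl(dimethyl)silyl]oxy}-6,7-dimethyl-3-oxooct-6-enoate, via acetoacetate dianion 6 (not isolated)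
Conditions: NaH, THF, 0 °C; n-BuLi, 0 °C; then 4, 0 °C; aqueous HCl
Reagents that add atoms: none
Why: γ-Alkylation of the acetoacetate dianion should occur at the more basic terminal carbanion in an SN2 reaction at the primary allylic bromide, because SN2′ attack would have to take place at a fully substituted alkene carbon.

Step 5
Reactants: 7 methyl (6Z)-8-{[tert-butyl(dimethyl)silyl]oxy}-6,7-dimethyl-3-oxooct-6-enoate
Product: 8 methyl (6Z)-8-hydroxy-6,7-dimethyl-3-oxooct-6-enoate
Conditions: HF·pyridine, THF, 0 °C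
Reagents that add atoms: none
Why: Fluoride-mediated cleavage of the silyl ether should free the allylic alcohol that directs the epoxidation, under conditions to which the β-keto ester is inert.

Step 6
Reactants: 8 methyl (6Z)-8-hydroxy-6,7-dimethyl-3-oxooct-6-enoate
Product: 9 methyl 5-[(2S,3R)-3-(hydroxymethyl)-2,3-dimethyloxiran-2-yl]-3-oxopentanoate
Conditions: Ti(OiPr)4 (20 mol %), D-(−)-diethyl tartrate (24 mol %), t-BuOOH, 4 Å molecular sieves, CH2Cl2, −20 °C
Reagents that add atoms: tert-butyl hydroperoxide, CC(C)(C)OO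
Why: Sharpless asymmetric epoxidation of the Z tetrasubstituted allylic alcohol should set both fully substituted oxirane carbons in one syn addition, the D-(−)-tartrate complex delivering oxygen to the face that makes the chain-bearing carbon S (the sense established for Z allylic alcohols of the nerol type).

Step 7
Reactants: 9 methyl 5-[(2S,3R)-3-(hydroxymethyl)-2,3-dimethyloxiran-2-yl]-3-oxopentanoate
Product: 10 methyl 5-[(2S,3S)-3-formyl-2,3-dimethyloxiran-2-yl]-3-oxopentanoate
Conditions: Dess–Martin periodinane, pyridine, CH2Cl2, 0 °C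
Reagents that add atoms: none
Why: Dess–Martin oxidation of the primary alcohol should give the epoxy aldehyde, which has no α-hydrogen and cannot epimerise (the descriptor at C-3 changes only through the priority switch).

Step 8
Reactants: 10 methyl 5-[(2S,3S)-3-formyl-2,3-dimethyloxiran-2-yl]-3-oxopentanoate
Product: 11 methyl 5-[(2S,3R)-3-ethenyl-2,3-dimethyloxiran-2-yl]-3-oxopentanoate
Conditions: Ph3PCH3Br, KN(SiMe3)2 (2.2 equiv each), THF, −78 to 0 °C
Reagents that add atoms: methyltriphenylphosphonium bromide, C[P+](c1ccccc1)(c1ccccc1)c1ccccc1.[Br-]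
Why: Wittig methylenation should convert the aldehyde into the vinyl group while the first equivalent of ylide parks the β-keto ester as its unreactive potassium enolate.

Step 9
Reactants: 11 methyl 5-[(2S,3R)-3-ethenyl-2,3-dimethyloxiran-2-yl]-3-oxopentanoate
Product: 13 (1S,5S,8S)-8-ethenyl-5,8-dimethyl-6-oxabicyclo[3.2.1]octane-2,7-dione, via hydroxy keto ester 12 (not isolated)
Conditions: Pd2(dba)3·CHCl3 (2.5 mol %), dppe (6 mol %), THF (0.01 M), 23 °C; then PPTS (10 mol %), toluene, 80 °C
Reagents that add atoms: none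
Why: Zerovalent palladium opens the vinyl epoxide with inversion at the allylic carbon to a zwitterionic π-allyl complex, its tertiary alkoxide deprotonates the β-keto ester within the same molecule, and the enolate carbon attacks the oxygen-bearing end of the allyl unit anti to palladium (intramolecular Tsuji–Trost alkylation of a 1,3-dicarbonyl by a vinyl epoxide under neutral conditions; the closest known case is the attack of stabilised carbon nucleophiles at the fully substituted allyl terminus derived from 2-methyl-2-vinyloxirane). The carbocycle closes in a 6-exo mode at that terminus, the alternative attack at the CH2 terminus needing an eight-membered ring, and the γ-lactone then closes by 5-exo-trig acyl substitution of the tertiary hydroxyl on the methyl ester under PPTS. The quaternary carbon C-8 is set by net retention (two inversions) and therefore follows the oxirane carbon fixed in step 6, while C-5 keeps its C–O bond throughout. C-1 is set dynamically: the β-keto ester epimerises through its enol and only the epimer with ester and hydroxyl 1,3-cis on the ring can lactonise, so both epimers of 12 drain into one bridged lactone that can no longer enolise at its bridgehead. The step needs C- rather than O-alkylation, proximal rather than distal attack and capture faster than π–σ–π face exchange, and these are secured by the soft doubly stabilised nucleophile, the ring size and the intramolecular ion pair.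

Step 10
Reactants: 13 (1S,5S,8S)-8-ethenyl-5,8-dimethyl-6-oxabicyclo[3.2.1]octane-2,7-dione
Product: 14 (1S,5S,8S)-8-ethenyl-2-hydroxy-5,8-dimethyl-2-(prop-1-en-2-yl)-6-oxabicyclo[3.2.1]octan-7-one (C-2 epimers)
Conditions: CH2=C(CH3)MgBr, CeCl3, THF, −78 °C
Reagents that add atoms: isopropenylmagnesium bromide, CC(=C)[Mg]Br
Why: Organocerium 1,2-addition should take place at the ketone in preference to the lactone, enolisation toward the bridgehead being impossible, and the configuration of the new carbinol carbon is irrelevant because that carbon becomes sp2 in step 11.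

Step 11
Reactants: 14 (1S,5S,8S)-8-ethenyl-2-hydroxy-5,8-dimethyl-2-(prop-1-en-2-yl)-6-oxabicyclo[3.2.1]octan-7-one (C-2 epimers)
Product: 16 (7S,8S,8aR)-8-ethenyl-7-hydroxy-4,7,8-trimethyl-3,5,6,7,8,8a-hexahydro-1H-isochromen-1-one, via Z allylic alcohol 15 (not isolated)
Conditions: Re2O7 (5 mol %), CH2Cl2, 0 to 23 °C
Reagents that add atoms: none
Why: Proposed new method: Re2O7 should equilibrate the tertiary alcohol with the E and Z primary allylic alcohols by suprafacial 1,3-transposition through perrhenate esters, and only the Z isomer 15 holds its CH2OH next to the lactone carbonyl, so acid-catalysed acyl transfer from the tertiary to the primary oxygen (downhill, primary for tertiary ester) removes it as the fused δ-lactone 16 whose ring fixes the tetrasubstituted alkene geometry; the closest known reaction type is the rhenium-oxo-catalysed transposition of allylic alcohols with thermodynamic trapping by a pendant electrophile.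

Step 12
Reactants: 16 (7S,8S,8aR)-8-ethenyl-7-hydroxy-4,7,8-trimethyl-3,5,6,7,8,8a-hexahydro-1H-isochromen-1-one
Product: 17 (7S,8S,8aR)-8-ethenyl-4,7,8-trimethyl-3,5,6,7,8,8a-hexahydro-1H-isochromene-1,7-diol (lactol; C-1 epimers)
Conditions: i-Bu2AlH (2.2 equiv), CH2Cl2, −78 °C
Reagents that add atoms: none
Why: Partial reduction of the δ-lactone with i-Bu2AlH at low temperature should stop at the lactol (one equivalent is consumed by the tertiary hydroxyl), and the allylic stereocentre next to the carbonyl is not touched under these non-basic conditions.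

Step 13
Reactants: 17 (7S,8S,8aR)-8-ethenyl-4,7,8-trimethyl-3,5,6,7,8,8a-hexahydro-1H-isochromene-1,7-diol
Product: 18 methyl (2E)-3-[(1R,2Z,5S,6S)-6-ethenyl-5-hydroxy-2-(1-hydroxypropan-2-ylidene)-5,6-dimethylcyclohexyl]prop-2-enoate
Conditions: Ph3P=CHCO2Me, toluene, 40 °C
Reagents that add atoms: methyl (triphenylphosphoranylidene)acetate, COC(=O)C=P(c1ccccc1)(c1ccccc1)c1ccccc1
Why: Wittig olefination of the open hydroxy aldehyde form of the lactol with the stabilised ylide should give the E enoate and release the Z allylic alcohol, the neutral conditions avoiding epimerisation and oxa-Michael closure.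

Step 14
Reactants: 18 methyl (2E)-3-[(1R,2Z,5S,6S)-6-ethenyl-5-hydroxy-2-(1-hydroxypropan-2-ylidene)-5,6-dimethylcyclohexyl]prop-2-enoate
Product: 19 methyl 3-[(1R,2Z,5S,6S)-6-ethenyl-5-hydroxy-2-(1-hydroxypropan-2-ylidene)-5,6-dimethylcyclohexyl]propanoate
Conditions: [(Ph3P)CuH]6, THF/H2O, 23 °C
Reagents that add atoms: none
Why: Conjugate reduction with the copper hydride hexamer is selective for the enoate and should leave the vinyl group, the tetrasubstituted alkene and the free hydroxyls untouched.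

Step 15
Reactants: 19 methyl 3-[(1R,2Z,5S,6S)-6-ethenyl-5-hydroxy-2-(1-hydroxypropan-2-ylidene)-5,6-dimethylcyclohexyl]propanoate
Product: 20 (1S,2S,3R,4Z)-2-ethenyl-4-(1-hydroxypropan-2-ylidene)-3-(3-hydroxypropyl)-1,2-dimethylcyclohexan-1-ol
Conditions: LiAlH4, THF, 0 °C
Reagents that add atoms: none
Why: LiAlH4 reduction of the ester should complete the 3-hydroxypropyl chain without affecting the isolated alkenes or any stereocentre.

Step 16
Reactants: 20 (1S,2S,3R,4Z)-2-ethenyl-4-(1-hydroxypropan-2-ylidene)-3-(3-hydroxypropyl)-1,2-dimethylcyclohexan-1-ol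
Product: 21 (1S,2S,3R,4Z)-4-(1-{[tert-butyl(dimethyl)silyl]oxy}propan-2-ylidene)-3-(3-{[tert-butyl(dimethyl)silyl]oxy}propyl)-2-ethenyl-1,2-dimethylcyclohexan-1-ol
Conditions: TBSCl (2.2 equiv), imidazole, DMF, 0 °C
Reagents that add atoms: tert-butyl(chloro)dimethylsilane, CC(C)(C)[Si](C)(C)Cl
Why: O-Silylation should take place only at the two primary hydroxyls, the hindered tertiary alcohol remaining free.

Step 17
Reactants: 22 3-methylbut-2-enal
Product: 23 (4S)-2-methylhept-2-en-6-yn-4-ol
Conditions: allenylboronic acid pinacol ester, (S)-TRIP phosphoric acid (5 mol %), 4 Å molecular sieves, toluene, −20 °C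
Reagents that add atoms: 4,4,5,5-tetramethyl-2-(propa-1,2-dien-1-yl)-1,3,2-dioxaborolane, C=C=CB1OC(C)(C)C(C)(C)O1
Why: Chiral phosphoric acid-catalysed propargylation (SE2′ addition of the allenylboronate through a closed six-membered transition state) should give the homopropargylic alcohol, the catalyst selecting the aldehyde face that leads to the S carbinol.

Step 18
Reactants: 23 (4S)-2-methylhept-2-en-6-yn-4-ol
Product: 24 tert-butyl(dimethyl){[(4S)-2-methylhept-2-en-6-yn-4-yl]oxy}silane
Conditions: TBSCl, imidazole, DMF, 23 °C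
Reagents that add atoms: tert-butyl(chloro)dimethylsilane, CC(C)(C)[Si](C)(C)Cl
Why: O-Silylation masks the acidic hydroxyl before the organoaluminium and organozinc steps.

Step 19
Reactants: 24 tert-butyl(dimethyl){[(4S)-2-methylhept-2-en-6-yn-4-yl]oxy}silane
Product: 26 tert-butyl{[(4S,6E)-7-iodo-2,6-dimethylhepta-2,6-dien-4-yl]oxy}dimethylsilane, via alkenylalane 25 (not isolated)
Conditions: Me3Al, Cp2ZrCl2 (25 mol %), CH2Cl2, 0 to 23 °C; then I2, THF, −30 °C
Reagents that add atoms: trimethylaluminium, C[Al](C)C; iodine, II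
Why: Zirconium-catalysed carboalumination (Negishi) adds methyl and aluminium syn across the terminal alkyne with methyl on the internal carbon, and iodinolysis with retention should give the E trisubstituted vinyl iodide.

Step 20
Reactants: 26 tert-butyl{[(4S,6E)-7-iodo-2,6-dimethylhepta-2,6-dien-4-yl]oxy}dimethylsilane; 27 (4-bromobut-1-yn-1-yl)(trimethyl)silane
Product: 29 tert-butyl{[(4S,6E)-2,6-dimethyl-11-(trimethylsilyl)undeca-2,6-dien-10-yn-4-yl]oxy}dimethylsilane, via alkylzinc bromide 28 (not isolated)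
Conditions: 27, Zn, LiCl, THF, 40 °C; then 26, Pd(PPh3)4 (5 mol %), THF, 23 °C
Reagents that add atoms: none
Why: Negishi coupling of the alkylzinc reagent with the vinyl iodide should proceed with retention of the alkene geometry, the alkynylsilane serving as a masked terminal alkyne for the next homologation.

Step 21
Reactants: 29 tert-butyl{[(4S,6E)-2,6-dimethyl-11-(trimethylsilyl)undeca-2,6-dien-10-yn-4-yl]oxy}dimethylsilane
Product: 30 tert-butyl{[(4S,6E)-2,6-dimethylundeca-2,6-dien-10-yn-4-yl]oxy}dimethylsilane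
Conditions: K2CO3, MeOH, 23 °C
Reagents that add atoms: none
Why: Base-mediated methanolysis removes the alkynyl trimethylsilyl group selectively, the silyl ether on oxygen being stable to these conditions.

Step 22
Reactants: 30 tert-butyl{[(4S,6E)-2,6-dimethylundeca-2,6-dien-10-yn-4-yl]oxy}dimethylsilane
Product: 32 tert-butyl{[(4S,6E,10E)-11-iodo-2,6,10-trimethylundeca-2,6,10-trien-4-yl]oxy}dimethylsilane, via alkenylalane 31 (not isolated)
Conditions: Me3Al, Cp2ZrCl2 (25 mol %), CH2Cl2, 0 to 23 °C; then I2, THF, −30 °C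
Reagents that add atoms: trimethylaluminium, C[Al](C)C; iodine, II
Why: A second zirconium-catalysed carboalumination–iodinolysis should set the other E trisubstituted alkene by the same syn addition.

Step 23
Reactants: 32 tert-butyl{[(4S,6E,10E)-11-iodo-2,6,10-trimethylundeca-2,6,10-trien-4-yl]oxy}dimethylsilane
Product: 33 (4S,6E,10E)-11-iodo-2,6,10-trimethylundeca-2,6,10-trien-4-ol
Conditions: Bu4NF, THF, 0 °C
Reagents that add atoms: none
Why: Fluoride cleavage of the silyl ether frees the allylic hydroxyl that directs the epoxidation.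

Step 24
Reactants: 33 (4S,6E,10E)-11-iodo-2,6,10-trimethylundeca-2,6,10-trien-4-ol
Product: 34 (1S,3E,7E)-1-[(2R)-3,3-dimethyloxiran-2-yl]-8-iodo-3,7-dimethylocta-3,7-dien-1-ol
Conditions: VO(acac)2 (5 mol %), t-BuOOH, CH2Cl2, 0 °C
Reagents that add atoms: tert-butyl hydroperoxide, CC(C)(C)OO
Why: Hydroxyl-directed vanadium-catalysed epoxidation should react only at the allylic alkene, and A(1,3) strain with the cis methyl group holds the carbinol hydrogen in the alkene plane so that oxygen is delivered syn to the hydroxyl to give the threo epoxy alcohol.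

Step 25
Reactants: 21 (1S,2S,3R,4Z)-4-(1-{[tert-butyl(dimethyl)silyl]oxy}propan-2-ylidene)-3-(3-{[tert-butyl(dimethyl)silyl]oxy}propyl)-2-ethenyl-1,2-dimethylcyclohexan-1-ol; 34 (1S,3E,7E)-1-[(2R)-3,3-dimethyloxiran-2-yl]-8-iodo-3,7-dimethylocta-3,7-dien-1-ol
Product: 36 (1S,2S,3R,4Z)-4-(1-{[tert-butyl(dimethyl)silyl]oxy}propan-2-ylidene)-3-(3-{[tert-butyl(dimethyl)silyl]oxy}propyl)-2-[(3E,7E,10S)-10-[(2R)-3,3-dimethyloxiran-2-yl]-10-hydroxy-4,8-dimethyldeca-3,7-dien-1-yl]-1,2-dimethylcyclohexan-1-ol, via B-alkylborane 35 (not isolated)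
Conditions: 9-BBN, THF, 23 °C; then 34, Pd(dppf)Cl2·CH2Cl2 (5 mol %), Ph3As, Cs2CO3, DMF/H2O, 23 °C
Reagents that add atoms: none
Why: Anti-Markovnikov hydroboration of the only accessible alkene (the vinyl group) followed by B-alkyl Suzuki–Miyaura coupling with the vinyl iodide should form the C–C bond with retention of the E geometry under conditions that spare the epoxy alcohol.

Step 26
Reactants: 36 (bis-silyl ether as named in step 25)
Product: 37 (1S,2S,3R,4Z)-2-[(3E,7E,10S)-10-[(2R)-3,3-dimethyloxiran-2-yl]-10-hydroxy-4,8-dimethyldeca-3,7-dien-1-yl]-4-(1-hydroxypropan-2-ylidene)-3-(3-hydroxypropyl)-1,2-dimethylcyclohexan-1-ol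
Conditions: Bu4NF, THF, 0 to 23 °C
Reagents that add atoms: none
Why: Fluoride-mediated desilylation should remove both primary silyl ethers without opening the epoxide.

Step 27
Reactants: 37 (tetraol as named in step 26)
Product: 38 (2Z)-2-[(2R,3S,4S)-3-[(3E,7E,10S)-10-[(2R)-3,3-dimethyloxiran-2-yl]-10-hydroxy-4,8-dimethyldeca-3,7-dien-1-yl]-4-hydroxy-2-(3-hydroxypropyl)-3,4-dimethylcyclohexylidene]propanal (target)
Conditions: MnO2, CH2Cl2, 23 °C
Reagents that add atoms: none
Why: MnO2 oxidises only the allylic primary alcohol, so the enal should form with the Z geometry fixed in step 11 while the other three hydroxyls and the epoxide stay intact.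

**Compound list**

1 | 2,3-dimethylmaleic anhydride | CC1=C(C)C(=O)OC1=O | starting material
2 | (2Z)-2,3-dimethylbut-2-ene-1,4-diol | OC/C(C)=C(C)\CO | intermediate
3 | (2Z)-4-{[tert-butyl(dimethyl)silyl]oxy}-2,3-dimethylbut-2-en-1-ol | CC(C)(C)[Si](C)(C)OC/C(C)=C(C)\CO | intermediate
4 | {[(2Z)-4-bromo-2,3-dimethylbut-2-en-1-yl]oxy}(tert-butyl)dimethylsilane | CC(C)(C)[Si](C)(C)OC/C(C)=C(C)\CBr | intermediate
5 | methyl 3-oxobutanoate | COC(=O)CC(C)=O | starting material
6 | methyl acetoacetate dianion (sodium lithium salt) | [CH2-]C(=O)[CH-]C(=O)OC.[Na+].[Li+] | intermediate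
7 | methyl (6Z)-8-{[tert-butyl(dimethyl)silyl]oxy}-6,7-dimethyl-3-oxooct-6-enoate | COC(=O)CC(=O)CC/C(C)=C(C)\CO[Si](C)(C)C(C)(C)C | intermediate
8 | methyl (6Z)-8-hydroxy-6,7-dimethyl-3-oxooct-6-enoate | COC(=O)CC(=O)CC/C(C)=C(C)\CO | intermediate
9 | methyl 5-[(2S,3R)-3-(hydroxymethyl)-2,3-dimethyloxiran-2-yl]-3-oxopentanoate | COC(=O)CC(=O)CC[C@]1(C)O[C@]1(C)CO | intermediate
10 | methyl 5-[(2S,3S)-3-formyl-2,3-dimethyloxiran-2-yl]-3-oxopentanoate | COC(=O)CC(=O)CC[C@]1(C)O[C@]1(C)C=O | intermediate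
11 | methyl 5-[(2S,3R)-3-ethenyl-2,3-dimethyloxiran-2-yl]-3-oxopentanoate | COC(=O)CC(=O)CC[C@]1(C)O[C@]1(C)C=C | intermediate
12 | methyl (2S,3S)-2-ethenyl-3-hydroxy-2,3-dimethyl-6-oxocyclohexane-1-carboxylate (C-1 epimers and enol) | COC(=O)C1C(=O)CC[C@](C)(O)[C@@]1(C)C=C | intermediate
13 | (1S,5S,8S)-8-ethenyl-5,8-dimethyl-6-oxabicyclo[3.2.1]octane-2,7-dione | O=C1CC[C@]2(C)OC(=O)[C@H]1[C@]2(C)C=C | intermediate
14 | (1S,5S,8S)-8-ethenyl-2-hydroxy-5,8-dimethyl-2-(prop-1-en-2-yl)-6-oxabicyclo[3.2.1]octan-7-one (C-2 epimers) | CC(=C)C1(O)CC[C@]2(C)OC(=O)[C@H]1[C@]2(C)C=C | intermediate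
15 | (1R,2Z,5S,8S)-8-ethenyl-2-(1-hydroxypropan-2-ylidene)-5,8-dimethyl-6-oxabicyclo[3.2.1]octan-7-one | OC/C(C)=C1/CC[C@]2(C)OC(=O)[C@H]1[C@]2(C)C=C | intermediate
16 | (7S,8S,8aR)-8-ethenyl-7-hydroxy-4,7,8-trimethyl-3,5,6,7,8,8a-hexahydro-1H-isochromen-1-one | CC1=C2CC[C@](C)(O)[C@@](C)(C=C)[C@@H]2C(=O)OC1 | intermediate
17 | (7S,8S,8aR)-8-ethenyl-4,7,8-trimethyl-3,5,6,7,8,8a-hexahydro-1H-isochromene-1,7-diol (C-1 epimers) | CC1=C2CC[C@](C)(O)[C@@](C)(C=C)[C@@H]2C(O)OC1 | intermediate
18 | methyl (2E)-3-[(1R,2Z,5S,6S)-6-ethenyl-5-hydroxy-2-(1-hydroxypropan-2-ylidene)-5,6-dimethylcyclohexyl]prop-2-enoate | C/C(CO)=C1\CC[C@](C)(O)[C@@](C)(C=C)[C@@H]1/C=C/C(=O)OC | intermediate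
19 | methyl 3-[(1R,2Z,5S,6S)-6-ethenyl-5-hydroxy-2-(1-hydroxypropan-2-ylidene)-5,6-dimethylcyclohexyl]propanoate | C/C(CO)=C1\CC[C@](C)(O)[C@@](C)(C=C)[C@@H]1CCC(=O)OC | intermediate
20 | (1S,2S,3R,4Z)-2-ethenyl-4-(1-hydroxypropan-2-ylidene)-3-(3-hydroxypropyl)-1,2-dimethylcyclohexan-1-ol | C/C(CO)=C1\CC[C@](C)(O)[C@@](C)(C=C)[C@@H]1CCCO | intermediate
21 | (1S,2S,3R,4Z)-4-(1-{[tert-butyl(dimethyl)silyl]oxy}propan-2-ylidene)-3-(3-{[tert-butyl(dimethyl)silyl]oxy}propyl)-2-ethenyl-1,2-dimethylcyclohexan-1-ol | C/C(CO[Si](C)(C)C(C)(C)C)=C1\CC[C@](C)(O)[C@@](C)(C=C)[C@@H]1CCCO[Si](C)(C)C(C)(C)C | intermediate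
22 | 3-methylbut-2-enal | CC(C)=CC=O | starting material
23 | (4S)-2-methylhept-2-en-6-yn-4-ol | C#CC[C@H](O)C=C(C)C | intermediate
24 | tert-butyl(dimethyl){[(4S)-2-methylhept-2-en-6-yn-4-yl]oxy}silane | C#CC[C@H](O[Si](C)(C)C(C)(C)C)C=C(C)C | intermediate
25 | [(1E,4S)-4-{[tert-butyl(dimethyl)silyl]oxy}-2,6-dimethylhepta-1,5-dien-1-yl]dimethylalumane | C[Al](C)/C=C(\C)C[C@H](O[Si](C)(C)C(C)(C)C)C=C(C)C | intermediate
26 | tert-butyl{[(4S,6E)-7-iodo-2,6-dimethylhepta-2,6-dien-4-yl]oxy}dimethylsilane | I/C=C(\C)C[C@H](O[Si](C)(C)C(C)(C)C)C=C(C)C | intermediate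
27 | (4-bromobut-1-yn-1-yl)(trimethyl)silane | C[Si](C)(C)C#CCCBr | starting material
28 | bromo[4-(trimethylsilyl)but-3-yn-1-yl]zinc | C[Si](C)(C)C#CCC[Zn]Br | intermediate
29 | tert-butyl{[(4S,6E)-2,6-dimethyl-11-(trimethylsilyl)undeca-2,6-dien-10-yn-4-yl]oxy}dimethylsilane | C[Si](C)(C)C#CCC/C=C(\C)C[C@H](O[Si](C)(C)C(C)(C)C)C=C(C)C | intermediate
30 | tert-butyl{[(4S,6E)-2,6-dimethylundeca-2,6-dien-10-yn-4-yl]oxy}dimethylsilane | C#CCC/C=C(\C)C[C@H](O[Si](C)(C)C(C)(C)C)C=C(C)C | intermediate
31 | [(1E,5E,8S)-8-{[tert-butyl(dimethyl)silyl]oxy}-2,6,10-trimethylundeca-1,5,9-trien-1-yl]dimethylalumane | C[Al](C)/C=C(\C)CC/C=C(\C)C[C@H](O[Si](C)(C)C(C)(C)C)C=C(C)C | intermediate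
32 | tert-butyl{[(4S,6E,10E)-11-iodo-2,6,10-trimethylundeca-2,6,10-trien-4-yl]oxy}dimethylsilane | I/C=C(\C)CC/C=C(\C)C[C@H](O[Si](C)(C)C(C)(C)C)C=C(C)C | intermediate
33 | (4S,6E,10E)-11-iodo-2,6,10-trimethylundeca-2,6,10-trien-4-ol | I/C=C(\C)CC/C=C(\C)C[C@H](O)C=C(C)C | intermediate
34 | (1S,3E,7E)-1-[(2R)-3,3-dimethyloxiran-2-yl]-8-iodo-3,7-dimethylocta-3,7-dien-1-ol | I/C=C(\C)CC/C=C(\C)C[C@H](O)[C@H]1OC1(C)C | intermediate
35 | (1S,2S,3R,4Z)-2-[2-(9-borabicyclo[3.3.1]nonan-9-yl)ethyl]-4-(1-{[tert-butyl(dimethyl)silyl]oxy}propan-2-ylidene)-3-(3-{[tert-butyl(dimethyl)silyl]oxy}propyl)-1,2-dimethylcyclohexan-1-ol | C/C(CO[Si](C)(C)C(C)(C)C)=C1\CC[C@](C)(O)[C@@](C)(CCB2C3CCCC2CCC3)[C@@H]1CCCO[Si](C)(C)C(C)(C)C | intermediate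
36 | (1S,2S,3R,4Z)-4-(1-{[tert-butyl(dimethyl)silyl]oxy}propan-2-ylidene)-3-(3-{[tert-butyl(dimethyl)silyl]oxy}propyl)-2-[(3E,7E,10S)-10-[(2R)-3,3-dimethyloxiran-2-yl]-10-hydroxy-4,8-dimethyldeca-3,7-dien-1-yl]-1,2-dimethylcyclohexan-1-ol | C/C(CO[Si](C)(C)C(C)(C)C)=C1\CC[C@](C)(O)[C@@](C)(CC/C=C(\C)CC/C=C(\C)C[C@H](O)[C@H]2OC2(C)C)[C@@H]1CCCO[Si](C)(C)C(C)(C)C | intermediate
37 | (1S,2S,3R,4Z)-2-[(3E,7E,10S)-10-[(2R)-3,3-dimethyloxiran-2-yl]-10-hydroxy-4,8-dimethyldeca-3,7-dien-1-yl]-4-(1-hydroxypropan-2-ylidene)-3-(3-hydroxypropyl)-1,2-dimethylcyclohexan-1-ol | C/C(CO)=C1\CC[C@](C)(O)[C@@](C)(CC/C=C(\C)CC/C=C(\C)C[C@H](O)[C@H]2OC2(C)C)[C@@H]1CCCO | intermediate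
38 | (2Z)-2-[(2R,3S,4S)-3-[(3E,7E,10S)-10-[(2R)-3,3-dimethyloxiran-2-yl]-10-hydroxy-4,8-dimethyldeca-3,7-dien-1-yl]-4-hydroxy-2-(3-hydroxypropyl)-3,4-dimethylcyclohexylidene]propanal | C/C(C=O)=C1\CC[C@](C)(O)[C@@](C)(CC/C=C(\C)CC/C=C(\C)C[C@H](O)[C@H]2OC2(C)C)[C@@H]1CCCO | target

**Step count and risks**

Total step count: 27 (steps 1–16 ring fragment, steps 17–24 side chain, steps 25–27 union and end game). Longest linear sequence: 19 steps (steps 1–16 and 25–27).

The three steps most likely to fail: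

1. Step 11 (Proposed new method). The allylic equilibration and the acyl shift may not mesh: acid-induced migration of the β,γ-alkene into conjugation, dehydration of the tertiary alcohols or incomplete E/Z funnelling could compete. The fallback uses known chemistry, sets out from 14 and returns at 16. Kinetic 1,3-transposition of 14 with Ph3SiOReO3 (5 mol %) and N,O-bis(trimethylsilyl)acetamide in Et2O at 0 °C traps the primary alcohols at once as trimethylsilyl ethers. The Z ether (1R,2Z,5S,8S)-8-ethenyl-5,8-dimethyl-2-{1-[(trimethylsilyl)oxy]propan-2-ylidene}-6-oxabicyclo[3.2.1]octan-7-one F1 is separated by chromatography, and the E ether is desilylated and returned to the same treatment. K2CO3 in MeOH then removes the silyl group to give 15 as an isolated compound, and PPTS in CH2Cl2 effects the translactonisation to 16 as a separate, mild operation.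

2. Step 9. Face exchange of the π-allyl complex through its unsubstituted CH2 terminus (π–σ–π) before the hindered C–C bond forms would erode the configuration of the quaternary carbon, and β-hydride loss to a diene can compete. The fallback sets out from 10 and returns at 13. Takai–Utimoto olefination of 10 (CH3CHI2, CrCl2, THF) gives methyl 5-{(2S,3R)-2,3-dimethyl-3-[(1E)-prop-1-en-1-yl]oxiran-2-yl}-3-oxopentanoate F2, whose allyl complex is substituted at both termini and keeps its configuration as in classical stereospecific Tsuji–Trost alkylations. The same palladium cyclisation gives methyl (2S,3S)-3-hydroxy-2,3-dimethyl-6-oxo-2-[(1E)-prop-1-en-1-yl]cyclohexane-1-carboxylate F3 (not isolated) and, after PPTS, (1S,5S,8S)-5,8-dimethyl-8-[(1E)-prop-1-en-1-yl]-6-oxabicyclo[3.2.1]octane-2,7-dione F4. Ethenolysis (ethylene, second-generation Hoveyda–Grubbs catalyst, CH2Cl2) then trims the propenyl group to the vinyl group of 13.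

3. Step 25. Hydroboration of the neopentyl vinyl group may be slow, the free hydroxyl consumes borane, and protodeboronation or β-hydride elimination can intervene during transmetalation. The fallback sets out from 21 and returns at 36. Hydroboration–oxidation (9-BBN; then NaOH, H2O2) gives (1S,2S,3R,4Z)-4-(1-{[tert-butyl(dimethyl)silyl]oxy}propan-2-ylidene)-3-(3-{[tert-butyl(dimethyl)silyl]oxy}propyl)-2-(2-hydroxyethyl)-1,2-dimethylcyclohexan-1-ol F5. Iodination (I2, PPh3, imidazole) gives the corresponding 2-(2-iodoethyl) compound F6, and zinc insertion (Zn, LiCl, THF) gives the alkylzinc iodide F7. Negishi coupling of F7 with 34 (Pd(PPh3)4, THF, 23 °C) forms the same C–C bond and gives 36.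

Further compounds
F1 | step 11 | (1R,2Z,5S,8S)-8-ethenyl-5,8-dimethyl-2-{1-[(trimethylsilyl)oxy]propan-2-ylidene}-6-oxabicyclo[3.2.1]octan-7-one | C[Si](C)(C)OC/C(C)=C1/CC[C@]2(C)OC(=O)[C@H]1[C@]2(C)C=C
F2 | step 9 | methyl 5-{(2S,3R)-2,3-dimethyl-3-[(1E)-prop-1-en-1-yl]oxiran-2-yl}-3-oxopentanoate | COC(=O)CC(=O)CC[C@]1(C)O[C@]1(C)/C=C/C
F3 | step 9 | methyl (2S,3S)-3-hydroxy-2,3-dimethyl-6-oxo-2-[(1E)-prop-1-en-1-yl]cyclohexane-1-carboxylate (C-1 epimers and enol) | COC(=O)C1C(=O)CC[C@](C)(O)[C@@]1(C)/C=C/C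
F4 | step 9 | (1S,5S,8S)-5,8-dimethyl-8-[(1E)-prop-1-en-1-yl]-6-oxabicyclo[3.2.1]octane-2,7-dione | O=C1CC[C@]2(C)OC(=O)[C@H]1[C@]2(C)/C=C/C
F5 | step 25 | (1S,2S,3R,4Z)-4-(1-{[tert-butyl(dimethyl)silyl]oxy}propan-2-ylidene)-3-(3-{[tert-butyl(dimethyl)silyl]oxy}propyl)-2-(2-hydroxyethyl)-1,2-dimethylcyclohexan-1-ol | C/C(CO[Si](C)(C)C(C)(C)C)=C1\CC[C@](C)(O)[C@@](C)(CCO)[C@@H]1CCCO[Si](C)(C)C(C)(C)C
F6 | step 25 | (1S,2S,3R,4Z)-4-(1-{[tert-butyl(dimethyl)silyl]oxy}propan-2-ylidene)-3-(3-{[tert-butyl(dimethyl)silyl]oxy}propyl)-2-(2-iodoethyl)-1,2-dimethylcyclohexan-1-ol | C/C(CO[Si](C)(C)C(C)(C)C)=C1\CC[C@](C)(O)[C@@](C)(CCI)[C@@H]1CCCO[Si](C)(C)C(C)(C)C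
F7 | step 25 | (1S,2S,3R,4Z)-4-(1-{[tert-butyl(dimethyl)silyl]oxy}propan-2-ylidene)-3-(3-{[tert-butyl(dimethyl)silyl]oxy}propyl)-2-[2-(iodozincio)ethyl]-1,2-dimethylcyclohexan-1-ol | C/C(CO[Si](C)(C)C(C)(C)C)=C1\CC[C@](C)(O)[C@@](C)(CC[Zn]I)[C@@H]1CCCO[Si](C)(C)C(C)(C)C
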